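## Analysis of the target

Target 18 is a 3,3''-biflavanone: two 2-(4-methoxyphenyl)chroman-4-one units joined by the C3–C3'' bond, with phloroglucinol-type benzo rings A and D, pyranone rings C and F, and anisyl rings B and E. The four stereocentres C2, C3, C3'' and C2'' are contiguous and all R, with H2 and H3 cis within each pyranone ring and the two halves homochiral, so the carbon skeleton is C2-symmetric. The symmetry is broken only at C7'', which carries OMe where C7 carries OH. The cis-2,3 relation is the less stable one, and C3–H and C3''–H are α to aryl ketones, so base or strong acid can epimerise them or open the rings by retro-oxa-Michael reaction. The C2–O1 and C2''–O1'' bonds are 4-methoxybenzylic aryl ether bonds and are open to acid ionisation and to hydrogenolysis. The hard parts are the central bond between two tertiary carbons inside a four-centre array, and the methylation of one of two equivalent 7-hydroxyls beside two chelated 5-hydroxyls. The strategy rests on one feature: C2–C3 (and C2''–C3'') joins an oxygen-bearing benzylic carbon to a carbon that carries C4, so that, if C4 (and C4'') is read as the inner carbon of a propenyl group, each of these bonds is the one a [2,3]-Wittig shift of a 4-methoxybenzyl allyl ether makes, and C3–C3'' is the central bond of a 1,3-diene.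

## Retrosynthetic reasoning

**18 to 17.** The O–CH3 bond at C7'' is cut last. It is the only element that breaks the C2 symmetry, so every earlier intermediate stays symmetric and each operation is done once for both halves. The forward reaction has to methylate one of two homotopic free 7-hydroxyls of 17, leave the chelated 5-hydroxyls alone, and use no base that would epimerise C3.

**17 to 16.** The four phenolic O–H bonds are traced to benzyl ethers. They survive base, oxidants and mild acid, and they leave under neutral conditions that do not enolise the ketones.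

**16 to 13 (through 14 and 15).** The C4–C4a and C4''–C4a'' aryl–acyl bonds are cut. An aryl ketone on a trioxygenated ring is the natural acylation retron, and the closure creates no stereocentre. Both ortho positions of each symmetric aryloxy ring are equivalent, so there is no regiochemical question. The forward reaction must acylate under conditions that the benzylic aryl ethers tolerate.

**13 to 12 to 10.** Each carboxyl carbon is traced through the aldehyde to the inner carbon of an (E)-propenyl group, so the C=C bonds are the ones cut. The propenyl group is what the sigmatropic step delivers. The two-carbon pieces lost here carry the carbons of the original chiral-pool centres, whose stereochemical information has already been passed on.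

**10 to 7 and 9.** The O1–C8a and O1''–C8a'' bonds are cut at the aryl carbon and not at C2. Bond formation at the aryl carbon leaves the carbinol C–O bond intact and so keeps the configuration, whereas displacement at the 4-methoxybenzylic carbon would invite ionisation. The aryl partner 9 comes from 8 by double O-benzylation.

**7 to 5 (through 6).** This is the key disconnection: the C2–C3 and C2''–C3'' bonds (C1–C2 and C3–C4 of the butane chain of 7) are cut. Each is the bond between carbanion carbon and γ-carbon of a [2,3]-Wittig shift, so both halves of 7 collapse onto the C2-symmetric (Z,Z)-diene bis-ether 5. The forward reaction makes two C–C bonds and four stereocentres from two existing centres and two alkene geometries.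

**5 to 3 and 4, 3 to 2, 2 to 1.** The benzylic O–CH2 bonds are cut to diol 3 and chloride 4. The Z,Z-diene comes from diyne 2, and the central C4–C5 bond of 2 comes from oxidative dimerisation of two molecules of alkynol 1. One chiral-pool alkynol thus supplies both controlling centres and the C2 symmetry.

## Alternatives that were turned down

**Alternative 1:** The C2–aryl and C2''–aryl bonds are cut, which leads to bichromone A1. Its benzo rings already carry the final oxygen pattern, with three benzyl ethers and the 7''-methyl ether. In the forward direction boronic acid A2 adds twice in 1,4-fashion under a monovalent rhodium catalyst with a chiral diene ligand, each rhodium enolate is protonated at C3, and the product is A3; one hydrogenolysis then finishes the synthesis.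
- **For it:** the end-game is the shortest of all, the catalyst fixes the absolute configuration at C2 and C2'', and the unsymmetrical methylation is built into A1. On this last point it is stronger than the chosen route, which ends with a statistical methylation.
- **Against it:** in A1 each enone α-carbon is fully substituted by the other chromone and flanked by a peri benzyloxy group, and conjugate arylation of such α-substituted chromones is much harder than that of the parent. C3 and C3'' arise by enolate protonation, which the ligand does not govern. The wanted cis relation is the less stable one and would have to form kinetically twice. The second addition runs on a chiral intermediate, with a matched or mismatched outcome. A1 also needs an unsymmetrical coupling of two different 3-functionalised chromones.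
- **Comparison:** the chosen route sets all four centres by intramolecular transfer from a defined centre and alkene geometry, and none by protonation. It pays with more steps and with the statistical last step.

**Alternative 2:** The two carbinol centres are traced to aryl ketones and C3/C3'' to the stereolabile α-carbons of diaroylsuccinate A4. In the forward direction both ketones are reduced by asymmetric transfer hydrogenation under dynamic kinetic resolution (a divalent ruthenium arene–sulfonyldiamine catalyst with a formate hydride source), and each alkoxide lactonises onto the distal ester to give bislactone A5.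
- **For it:** A4 is achiral and quickly made, four stereocentres are set catalytically in one operation, and no chiral-pool carbons are thrown away. Up to the stereo-tetrad it is clearly more economical than the four steps to 7.
- **Against it:** in A5 each carbinol oxygen is acylated by the carbonyl carbon of the other half, whereas the flavanone needs that oxygen bound to an aryl ring on its own half. Both lactones must therefore be opened by an ortho-functionalised aryl carbon nucleophile and the freed hydroxyls cyclised onto the new aryl ketones. The intermediates are β-hydroxy ketones, which under the basic closure conditions are prone to retro-aldol cleavage and dehydration. The exo,exo outcome of two coupled reductions is also not secured, because the second one runs on a lactone whose α-centre is under substrate control.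
- **Comparison:** the chosen route keeps the carbinol oxygens free for direct O-arylation and never passes a β-hydroxy ketone. It concedes the catalytic economy of the stereo-tetrad.

**Alternative 3:** Rings A and D themselves are cut at C4a–C5 and C8–C8a (and the counterparts), leaving bis-dihydropyranone A6 with a sulfinyl group on each C4a, and silyloxy diene A7. In the forward direction two molecules of A7 add across the activated C4a=C8a bonds, and loss of the sulfinyl groups and of the acetal methoxy groups with desilylation aromatises both rings to tetrol A8, which is identical with 17.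
- **For it:** no protecting groups on the phloroglucinol oxygens, no acid-mediated acylation and no hydrogenolysis near the benzylic C2–O bonds, and complete regiocontrol of the 5,7-dioxygenation. In protecting-group economy it is stronger.
- **Against it:** all four stereocentres must already sit in A6, and this strategy does nothing to make them. The C3–C3'' bond between two enolisable dihydropyranones with cis-2,3 substituents is the real problem, moved one stage back. The annulation needs Lewis acid or fluoride activation beside the enolisable C3 centres. The sulfinyl activation costs extra steps and adds two stereogenic sulfur atoms. The route ends at A8, so the statistical methylation remains, and on that point the two routes are equal.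
- **Comparison:** the chosen route takes the aromatic rings from 9 and spends its effort on the stereo-tetrad.

Key step: step 4

Remark on the chemistry: the target is read as the (2R,3R,2''R,3''R) isomer, with H2/H3 and H2''/H3'' cis and the halves homochiral, so that the two 7-hydroxyls of 17 are homotopic; 1, 4 and 8 are taken as commercial.

## Route

Step 1
Reactants: 1 (S)-but-3-yn-2-ol (two molecules)
Product: 2 (2S,7S)-octa-3,5-diyne-2,7-diol
Conditions: CuCl (10 mol %), TMEDA (20 mol %), O2 (1 atm), acetone, rt
Reagents that add atoms: second molecule of 1, (S)-but-3-yn-2-ol, C[C@H](O)C#C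
Why: Glaser–Hay oxidative homocoupling joins two molecules of the terminal alkyne at their sp carbons, with O2 as the terminal oxidant and water as the only by-product; the carbinol centres are not involved and keep the (S) configuration.

Step 2
Reactants: 2 (2S,7S)-octa-3,5-diyne-2,7-diol
Product: 3 (2S,3Z,5Z,7S)-octa-3,5-diene-2,7-diol
Conditions: Zn dust activated with Cu(OAc)2 and AgNO3, MeOH/H2O 1:1, rt to 40 °C
Reagents that add atoms: none
Why: Boland-type reduction of a conjugated diyne on the activated zinc surface delivers hydrogen cis to each triple bond and should stop at the (Z,Z)-diene; the propargylic hydroxyls assist the reduction and the carbinol centres are untouched.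

Step 3
Reactants: 3 (2S,3Z,5Z,7S)-octa-3,5-diene-2,7-diol; 4 4-methoxybenzyl chloride
Product: 5 (2S,3Z,5Z,7S)-2,7-bis[(4-methoxybenzyl)oxy]octa-3,5-diene
Conditions: NaH (2.4 equiv), DMF/THF, 0 °C; 4 (2.4 equiv), n-Bu4NI (cat.), 0 °C to rt
Reagents that add atoms: none
Why: Williamson etherification of both secondary alkoxides with a reactive benzylic chloride; no bond to a stereocentre or to the diene is broken.

Step 4
Reactants: 5 (2S,3Z,5Z,7S)-2,7-bis[(4-methoxybenzyl)oxy]octa-3,5-diene
Product: 7 (1R,2R,3R,4R)-1,4-bis(4-methoxyphenyl)-2,3-bis[(E)-prop-1-en-1-yl]butane-1,4-diol, via mono-rearranged lithium alkoxide 6 (not isolated)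
Conditions: n-BuLi (3 equiv), THF, −78 to −30 °C; then H2O
Reagents that add atoms: none
Why: n-BuLi removes one proton from each OCH2Ar group, and each α-alkoxybenzyllithium attacks the γ-carbon of its allylic ether through a five-membered envelope transition state while the O–C(allyl) bond breaks, a suprafacial [2,3]-Wittig shift; the closest known reaction is the [2,3]-Wittig rearrangement of benzyl ethers of secondary (Z)-allylic alcohols with 1,3-chirality transfer. No ring closes; the two new C–C bonds are the future C2–C3 and C2''–C3'' bonds, and the two new C=C bonds are the (E)-propenyl groups. C3 and C3'' are controlled by the (S) ether carbons: allylic 1,3-strain against the cis substituent of the Z-alkene puts the ether hydrogen and not the methyl group in the alkene plane, so oxygen leaves and carbon arrives on one defined face and the methyl group ends trans on the new double bond. C2 and C2'' are controlled by the Z geometry: the aryl group takes the exo position on the envelope, which for a Z-alkene gives the syn carbinol/allyl relation that becomes cis-2,3 in the chromanone. The first shift gives alkoxide 6, and the second runs on its remaining (Z)-allylic ether under the control of that ether's own (S) centre, so both halves should end (R,R). The step needs lithiation at the benzylic CH2 and not at the dienylic OCH methine, which the easier access to the primary benzylic site should secure, and it needs the [2,3] shift to outrun the [1,2] shift, which the low temperature should secure.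

Step 5
Reactants: 8 5-bromobenzene-1,3-diol
Product: 9 1,3-bis(benzyloxy)-5-bromobenzene
Conditions: BnBr (2.3 equiv), K2CO3, DMF, rt to 60 °C
Reagents that add atoms: benzyl bromide, BrCc1ccccc1
Why: Williamson O-benzylation of both phenols; the aryl bromide is inert under these conditions.

Step 6
Reactants: 7 (1R,2R,3R,4R)-1,4-bis(4-methoxyphenyl)-2,3-bis[(E)-prop-1-en-1-yl]butane-1,4-diol; 9 1,3-bis(benzyloxy)-5-bromobenzene
Product: 10 (1R,2R,3R,4R)-1,4-bis[3,5-bis(benzyloxy)phenoxy]-1,4-bis(4-methoxyphenyl)-2,3-bis[(E)-prop-1-en-1-yl]butane
Conditions: [Pd(allyl)Cl]2 (5 mol %), RockPhos (12 mol %), Cs2CO3 (4 equiv), 9 (3 equiv), toluene, 90 °C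
Reagents that add atoms: none
Why: Palladium-catalysed C–O cross-coupling (Buchwald–Hartwig etherification) of a secondary alcohol with an aryl bromide; the bulky biarylphosphine favours C–O reductive elimination over β-hydride elimination, and the carbinol C–O bonds are not broken, so both centres keep their configuration.

Step 7
Reactants: 10 (1R,2R,3R,4R)-1,4-bis[3,5-bis(benzyloxy)phenoxy]-1,4-bis(4-methoxyphenyl)-2,3-bis[(E)-prop-1-en-1-yl]butane
Product: 12 (2R,3R)-2,3-bis{(R)-[3,5-bis(benzyloxy)phenoxy](4-methoxyphenyl)methyl}butanedial, via bis-diol 11 (not isolated)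
Conditions: OsO4 (5 mol %), NaIO4 (8 equiv), 2,6-lutidine (4 equiv), 1,4-dioxane/H2O 3:1, rt; used crude
Reagents that add atoms: osmium tetroxide, O=[Os](=O)(=O)=O; sodium periodate, [Na+].[O-]I(=O)(=O)=O
Why: Lemieux–Johnson cleavage: catalytic dihydroxylation of both propenyl groups to bis-diol 11 and periodate cleavage of each glycol; the buffered, nearly neutral medium should spare the α-centres and the β-aryloxy groups, and the arenes are inert to both oxidants.

Step 8
Reactants: 12 (2R,3R)-2,3-bis{(R)-[3,5-bis(benzyloxy)phenoxy](4-methoxyphenyl)methyl}butanedial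
Product: 13 (2R,3R)-2,3-bis{(R)-[3,5-bis(benzyloxy)phenoxy](4-methoxyphenyl)methyl}butanedioic acid
Conditions: NaClO2, NaH2PO4, 2-methylbut-2-ene (large excess), t-BuOH/H2O, 0 °C to rt
Reagents that add atoms: sodium chlorite, [Na+].[O-]Cl=O
Why: Pinnick oxidation converts both aldehydes to acids under weakly acidic conditions that do not enolise the α-carbons; the alkene scavenger should intercept hypochlorous acid before it can chlorinate the electron-rich rings.

Step 9
Reactants: 13 (2R,3R)-2,3-bis{(R)-[3,5-bis(benzyloxy)phenoxy](4-methoxyphenyl)methyl}butanedioic acid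
Product: 16 (2R,3R,2''R,3''R)-5,7,5'',7''-tetrakis(benzyloxy)-4',4'''-dimethoxy-3,3''-biflavanone, via succinic anhydride 14 (not isolated), via mono-chromanone acid 15 (not isolated)
Conditions: (CF3CO)2O (3 equiv), CH2Cl2, 0 °C to rt
Reagents that add atoms: none
Why: Double intramolecular Friedel–Crafts acylation: the reagent first dehydrates the succinic diacid to trans anhydride 14, an ortho carbon of the neighbouring aryloxy ring attacks one carbonyl in a six-membered closure to give acid 15, and the freed carboxyl is activated by a second equivalent of the reagent for the second closure. Both ortho positions of each aryloxy ring are equivalent and far more nucleophilic than the anisyl rings, so only chromanones should form, and no stereocentre is touched as long as the medium stays weakly acidic.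

Step 10
Reactants: 16 (2R,3R,2''R,3''R)-5,7,5'',7''-tetrakis(benzyloxy)-4',4'''-dimethoxy-3,3''-biflavanone
Product: 17 (2R,3R,2''R,3''R)-5,7,5'',7''-tetrahydroxy-4',4'''-dimethoxy-3,3''-biflavanone
Conditions: H2 (1 atm), 10% Pd/C, EtOAc/MeOH, rt, stopped at full debenzylation
Reagents that add atoms: none
Why: Hydrogenolysis of four aryl benzyl ethers under neutral conditions, which cannot enolise C3 or C3''; primary benzyl ethers should cleave faster than the ring C2–O1 bonds.

Step 11
Reactants: 17 (2R,3R,2''R,3''R)-5,7,5'',7''-tetrahydroxy-4',4'''-dimethoxy-3,3''-biflavanone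
Product: 18 (2R,3R,2''R,3''R)-5,7,5''-trihydroxy-7'',4',4'''-trimethoxy-3,3''-biflavanone
Conditions: Me3SiCHN2 (1.0 equiv), MeOH/toluene 1:4, 0 °C; unreacted 17 recovered
Reagents that add atoms: trimethylsilyldiazomethane, C[Si](C)(C)C=[N+]=[N-]
Why: O-methylation of a phenol by a diazoalkane: only the free, more acidic 7-hydroxyls (para to the carbonyl) protonate the reagent, methanol then releases diazomethane, which methylates the phenoxide, and the chelated 5-hydroxyls do not react. With one equivalent the two homotopic 7-hydroxyls react statistically, so 18 should be the largest fraction beside recovered 17 and some 7,7''-dimethyl ether, and the neutral medium leaves the cis C2/C3 relations untouched.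

## Compound list

1 | (S)-but-3-yn-2-ol | C[C@H](O)C#C | starting material
2 | (2S,7S)-octa-3,5-diyne-2,7-diol | C[C@H](O)C#CC#C[C@H](C)O | intermediate
3 | (2S,3Z,5Z,7S)-octa-3,5-diene-2,7-diol | C[C@H](O)/C=C\C=C/[C@H](C)O | intermediate
4 | 4-methoxybenzyl chloride | COc1ccc(CCl)cc1 | starting material
5 | (2S,3Z,5Z,7S)-2,7-bis[(4-methoxybenzyl)oxy]octa-3,5-diene | C[C@H](OCc1ccc(OC)cc1)/C=C\C=C/[C@H](C)OCc1ccc(OC)cc1 | intermediate
6 | lithium (1R,2R,3Z,5S)-5-[(4-methoxybenzyl)oxy]-1-(4-methoxyphenyl)-2-[(E)-prop-1-en-1-yl]hex-3-en-1-olate | COc1ccc([C@H](O[Li])[C@H](/C=C/C)/C=C\[C@H](C)OCc2ccc(OC)cc2)cc1 | intermediate (not isolated)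
7 | (1R,2R,3R,4R)-1,4-bis(4-methoxyphenyl)-2,3-bis[(E)-prop-1-en-1-yl]butane-1,4-diol | COc1ccc([C@H](O)[C@H](/C=C/C)[C@@H](/C=C/C)[C@@H](O)c2ccc(OC)cc2)cc1 | intermediate
8 | 5-bromobenzene-1,3-diol | Oc1cc(O)cc(Br)c1 | starting material
9 | 1,3-bis(benzyloxy)-5-bromobenzene | Brc1cc(OCc2ccccc2)cc(OCc2ccccc2)c1 | intermediate
10 | (1R,2R,3R,4R)-1,4-bis[3,5-bis(benzyloxy)phenoxy]-1,4-bis(4-methoxyphenyl)-2,3-bis[(E)-prop-1-en-1-yl]butane | COc1ccc([C@H](Oc2cc(OCc3ccccc3)cc(OCc3ccccc3)c2)[C@H](/C=C/C)[C@@H](/C=C/C)[C@@H](Oc2cc(OCc3ccccc3)cc(OCc3ccccc3)c2)c2ccc(OC)cc2)cc1 | intermediate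
11 | bis-diol of 10: each propenyl group replaced by a 1,2-dihydroxypropyl group (mixture at the four new carbinol carbons) | COc1ccc([C@H](Oc2cc(OCc3ccccc3)cc(OCc3ccccc3)c2)[C@H](C(O)C(C)O)[C@@H](C(O)C(C)O)[C@@H](Oc2cc(OCc3ccccc3)cc(OCc3ccccc3)c2)c2ccc(OC)cc2)cc1 | intermediate (not isolated)
12 | (2R,3R)-2,3-bis{(R)-[3,5-bis(benzyloxy)phenoxy](4-methoxyphenyl)methyl}butanedial | COc1ccc([C@H](Oc2cc(OCc3ccccc3)cc(OCc3ccccc3)c2)[C@H](C=O)[C@@H](C=O)[C@@H](Oc2cc(OCc3ccccc3)cc(OCc3ccccc3)c2)c2ccc(OC)cc2)cc1 | intermediate
13 | (2R,3R)-2,3-bis{(R)-[3,5-bis(benzyloxy)phenoxy](4-methoxyphenyl)methyl}butanedioic acid | COc1ccc([C@H](Oc2cc(OCc3ccccc3)cc(OCc3ccccc3)c2)[C@H](C(=O)O)[C@@H](C(=O)O)[C@@H](Oc2cc(OCc3ccccc3)cc(OCc3ccccc3)c2)c2ccc(OC)cc2)cc1 | intermediate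
14 | (3R,4R)-3,4-bis{(R)-[3,5-bis(benzyloxy)phenoxy](4-methoxyphenyl)methyl}oxolane-2,5-dione | COc1ccc([C@H](Oc2cc(OCc3ccccc3)cc(OCc3ccccc3)c2)[C@@H]2C(=O)OC(=O)[C@H]2[C@@H](Oc2cc(OCc3ccccc3)cc(OCc3ccccc3)c2)c2ccc(OC)cc2)cc1 | intermediate (not isolated)
15 | (2R,3R)-2-[(2R,3R)-5,7-bis(benzyloxy)-2-(4-methoxyphenyl)-4-oxochroman-3-yl]-3-[3,5-bis(benzyloxy)phenoxy]-3-(4-methoxyphenyl)propanoic acid | COc1ccc([C@@H]2Oc3cc(OCc4ccccc4)cc(OCc4ccccc4)c3C(=O)[C@@H]2[C@@H](C(=O)O)[C@@H](Oc2cc(OCc3ccccc3)cc(OCc3ccccc3)c2)c2ccc(OC)cc2)cc1 | intermediate (not isolated)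
16 | (2R,3R,2''R,3''R)-5,7,5'',7''-tetrakis(benzyloxy)-4',4'''-dimethoxy-3,3''-biflavanone | COc1ccc([C@@H]2Oc3cc(OCc4ccccc4)cc(OCc4ccccc4)c3C(=O)[C@@H]2[C@H]2C(=O)c3c(OCc4ccccc4)cc(OCc4ccccc4)cc3O[C@H]2c2ccc(OC)cc2)cc1 | intermediate
17 | (2R,3R,2''R,3''R)-5,7,5'',7''-tetrahydroxy-4',4'''-dimethoxy-3,3''-biflavanone | COc1ccc([C@@H]2Oc3cc(O)cc(O)c3C(=O)[C@@H]2[C@H]2C(=O)c3c(O)cc(O)cc3O[C@H]2c2ccc(OC)cc2)cc1 | intermediate
18 | (2R,3R,2''R,3''R)-5,7,5''-trihydroxy-7'',4',4'''-trimethoxy-3,3''-biflavanone | COc1ccc([C@@H]2Oc3cc(O)cc(O)c3C(=O)[C@@H]2[C@H]2C(=O)c3c(O)cc(OC)cc3O[C@H]2c2ccc(OC)cc2)cc1 | target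

## Step count and least certain steps

Total: 11 steps. Longest linear sequence: 10 steps (steps 1–4 and 6–11); step 5 is a one-step side branch.

**Step 4 (key step).**
- What may go wrong: lithiation at the dienylic OCH methine in place of the benzylic CH2, which would delocalise the anion over the diene, scramble the ether centre and the alkene geometry, and open [1,2] and [1,4] shifts. The para-methoxy group may also slow the benzylic deprotonation. The second shift may be less syn-selective or incomplete, because the cis substituent is then a bulky branched carbon.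
- Fallback: the carbanions are generated without any deprotonation. It sets out from 3 and 4 and comes back at 7. Chloride 4 and thiophenol (K2CO3, acetone) give 4-methoxybenzyl phenyl sulfide F1. N-Chlorosuccinimide converts it to chloro(4-methoxyphenyl)methyl phenyl sulfide F2. Diol 3 with F2 and i-Pr2NEt gives the bis(O,S-acetal) F3. Lithium naphthalenide in THF at −78 °C cleaves each benzylic C–S bond reductively, so the α-alkoxybenzyllithium can form only at the benzylic carbon, and the same two [2,3] shifts lead to 7 after aqueous quench.

**Step 6.**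
- What may go wrong: β-hydride elimination from the palladium alkoxide of a hindered benzylic carbinol, which oxidises the alcohol and reduces the aryl bromide, or β-carbon elimination (retro-allylation) of the homoallylic alkoxide. The second arylation may also stall for steric reasons.
- Fallback: the polarity of the aryl partner is reversed. It sets out from 7 and 9 and comes back at 10. Bromide 9 (n-BuLi, then B(Oi-Pr)3, then aqueous KHF2) gives potassium [3,5-bis(benzyloxy)phenyl]trifluoroborate F4. Oxidative copper coupling of 7 with F4 (Cu(OAc)2 as the divalent copper source, DMAP, 4 Å molecular sieves, O2, CH2Cl2, rt) forms the aryl ethers at room temperature without a palladium alkoxide and without strong base.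

**Step 7 (with step 8).**
- What may go wrong: E1cB loss of the β-aryloxy group from the enolisable dialdehyde, or epimerisation at its α-carbons, while 12 stands in the buffered medium or is handled.
- Fallback: the alkenes are cleaved straight to the acid level so that the aldehyde never accumulates. It sets out from 10 and comes back at 13, and no new compound is isolated. OsO4 (cat.) with KHSO5 (Oxone) in DMF at rt oxidises each aldehyde as it forms, in a medium that is acidic and not basic.

**Step 9.**
- What may go wrong: ionisation of the 4-methoxybenzylic aryl ether bonds in the acidic medium before ring closure, with loss of configuration at the future C2 or elimination. Anhydride 14 may acylate sluggishly, the reagent may trifluoroacetylate the electron-rich aryloxy rings before they close, and C3 may enolise after closure.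
- Fallback: the rings are closed one at a time under buffered, non-protic activation. It sets out from 13 and comes back at 16 through 15. Acetic anhydride dehydrates 13 to isolated 14. Allyl alcohol with DMAP opens 14 to the allyl half-ester F5. 1-Chloro-N,N,2-trimethylprop-1-en-1-amine converts the free carboxyl in the flask to the acid chloride F6, which AgOTf and 2,6-di-tert-butyl-4-methylpyridine close at −40 °C to the chromanone allyl ester F7. Pd(PPh3)4 with PhSiH3 removes the allyl group under neutral conditions to give 15. The same chloro-enamine converts 15 to the acid chloride F8, and AgOTf with the pyridine base closes the second ring to 16.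

**Step 10.**
- What may go wrong: hydrogenolytic opening of the benzylic C2–O1 bonds, or reduction of the ketones, on prolonged exposure.
- Fallback: Lewis-acid debenzylation in place of hydrogenolysis. It sets out from 16 and comes back at 17 with no new compound. BCl3 with pentamethylbenzene as cation scavenger in CH2Cl2 at −78 °C removes the aryl benzyl ethers.

**Step 11.**
- What may go wrong: over-methylation to the 7,7''-dimethyl ether, which cannot be recycled. The starting tetrol, the product and the dimethyl ether may separate poorly, and the chelated 5-hydroxyls may be partly methylated if excess reagent is used.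
- Fallback: the statistical event is moved to a reversible protection. It sets out from 17 and comes back at 18. One equivalent of t-BuPh2SiCl with imidazole gives the 7-mono-silyl ether F9, which differs strongly in polarity from 17 and from the 7,7''-bis-silyl ether F10; F10 can be desilylated back to 17 with HF·pyridine. Excess Me3SiCHN2 then methylates the one remaining free 7''-hydroxyl of F9 to completion and gives the 7-silyl 7''-methyl ether F11. HF·pyridine removes the silyl group to give 18.

## Further compounds

F1 | step 4 | 4-methoxybenzyl phenyl sulfide | COc1ccc(CSc2ccccc2)cc1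
F2 | step 4 | chloro(4-methoxyphenyl)methyl phenyl sulfide | COc1ccc(C(Cl)Sc2ccccc2)cc1
F3 | step 4 | (2S,3Z,5Z,7S)-2,7-bis[(4-methoxyphenyl)(phenylsulfanyl)methoxy]octa-3,5-diene (mixture at the two acetal carbons) | C[C@H](OC(Sc1ccccc1)c1ccc(OC)cc1)/C=C\C=C/[C@H](C)OC(Sc1ccccc1)c1ccc(OC)cc1
F4 | step 6 | potassium [3,5-bis(benzyloxy)phenyl]trifluoroborate | [K+].F[B-](F)(F)c1cc(OCc2ccccc2)cc(OCc2ccccc2)c1
F0 | step 7 | none | none
F5 | step 9 | (2R,3R)-4-(allyloxy)-2,3-bis{(R)-[3,5-bis(benzyloxy)phenoxy](4-methoxyphenyl)methyl}-4-oxobutanoic acid | COc1ccc([C@H](Oc2cc(OCc3ccccc3)cc(OCc3ccccc3)c2)[C@H](C(=O)OCC=C)[C@@H](C(=O)O)[C@@H](Oc2cc(OCc3ccccc3)cc(OCc3ccccc3)c2)c2ccc(OC)cc2)cc1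
F6 | step 9 | allyl (2R,3R)-4-chloro-2,3-bis{(R)-[3,5-bis(benzyloxy)phenoxy](4-methoxyphenyl)methyl}-4-oxobutanoate (not isolated) | COc1ccc([C@H](Oc2cc(OCc3ccccc3)cc(OCc3ccccc3)c2)[C@H](C(=O)OCC=C)[C@@H](C(=O)Cl)[C@@H](Oc2cc(OCc3ccccc3)cc(OCc3ccccc3)c2)c2ccc(OC)cc2)cc1
F7 | step 9 | allyl (2R,3R)-2-[(2R,3R)-5,7-bis(benzyloxy)-2-(4-methoxyphenyl)-4-oxochroman-3-yl]-3-[3,5-bis(benzyloxy)phenoxy]-3-(4-methoxyphenyl)propanoate | COc1ccc([C@@H]2Oc3cc(OCc4ccccc4)cc(OCc4ccccc4)c3C(=O)[C@@H]2[C@@H](C(=O)OCC=C)[C@@H](Oc2cc(OCc3ccccc3)cc(OCc3ccccc3)c2)c2ccc(OC)cc2)cc1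
F8 | step 9 | (2R,3R)-2-[(2R,3R)-5,7-bis(benzyloxy)-2-(4-methoxyphenyl)-4-oxochroman-3-yl]-3-[3,5-bis(benzyloxy)phenoxy]-3-(4-methoxyphenyl)propanoyl chloride (not isolated) | COc1ccc([C@@H]2Oc3cc(OCc4ccccc4)cc(OCc4ccccc4)c3C(=O)[C@@H]2[C@@H](C(=O)Cl)[C@@H](Oc2cc(OCc3ccccc3)cc(OCc3ccccc3)c2)c2ccc(OC)cc2)cc1
F0 | step 10 | none | none
F9 | step 11 | 7-O-(tert-butyldiphenylsilyl) ether of 17 | COc1ccc([C@@H]2Oc3cc(O[Si](c4ccccc4)(c4ccccc4)C(C)(C)C)cc(O)c3C(=O)[C@@H]2[C@H]2C(=O)c3c(O)cc(O)cc3O[C@H]2c2ccc(OC)cc2)cc1
F10 | step 11 | 7,7''-bis-O-(tert-butyldiphenylsilyl) ether of 17 | COc1ccc([C@@H]2Oc3cc(O[Si](c4ccccc4)(c4ccccc4)C(C)(C)C)cc(O)c3C(=O)[C@@H]2[C@H]2C(=O)c3c(O)cc(O[Si](c4ccccc4)(c4ccccc4)C(C)(C)C)cc3O[C@H]2c2ccc(OC)cc2)cc1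
F11 | step 11 | 7-O-(tert-butyldiphenylsilyl) 7''-O-methyl ether of 17 | COc1ccc([C@@H]2Oc3cc(O[Si](c4ccccc4)(c4ccccc4)C(C)(C)C)cc(O)c3C(=O)[C@@H]2[C@H]2C(=O)c3c(O)cc(OC)cc3O[C@H]2c2ccc(OC)cc2)cc1
A1 | alternative 1 | 5,7-bis(benzyloxy)-3-[5-(benzyloxy)-7-methoxy-4-oxo-4H-chromen-3-yl]-4H-chromen-4-one | O=c1c(-c2coc3cc(OC)cc(OCc4ccccc4)c3c2=O)coc2cc(OCc3ccccc3)cc(OCc3ccccc3)c12
A2 | alternative 1 | 4-methoxyphenylboronic acid | COc1ccc(B(O)O)cc1
A3 | alternative 1 | (2R,3R,2''R,3''R)-5,7,5''-tris(benzyloxy)-7'',4',4'''-trimethoxy-3,3''-biflavanone | COc1ccc([C@@H]2Oc3cc(OCc4ccccc4)cc(OCc4ccccc4)c3C(=O)[C@@H]2[C@H]2C(=O)c3c(OCc4ccccc4)cc(OC)cc3O[C@H]2c2ccc(OC)cc2)cc1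
A4 | alternative 2 | dimethyl 2,3-bis(4-methoxybenzoyl)butanedioate (stereolabile) | COC(=O)C(C(=O)c1ccc(OC)cc1)C(C(=O)OC)C(=O)c1ccc(OC)cc1
A5 | alternative 2 | exo,exo cis-fused 4,8-bis(4-methoxyphenyl)-3,7-dioxabicyclo[3.3.0]octane-2,6-dione | COc1ccc([C@@H]2OC(=O)[C@@H]3[C@H]2C(=O)O[C@H]3c2ccc(OC)cc2)cc1
A6 | alternative 3 | (2R,3R,2'R,3'R)-2,2'-bis(4-methoxyphenyl)-5,5'-bis(phenylsulfinyl)-2,2',3,3'-tetrahydro-[3,3'-bipyran]-4,4'-dione (sulfinyl group drawn as phenylsulfinyl) | COc1ccc([C@@H]2OC=C(S(=O)c3ccccc3)C(=O)[C@@H]2[C@H]2C(=O)C(S(=O)c3ccccc3)=CO[C@H]2c2ccc(OC)cc2)cc1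
A7 | alternative 3 | 1-methoxy-1,3-bis(trimethylsilyloxy)buta-1,3-diene | COC(O[Si](C)(C)C)=CC(=C)O[Si](C)(C)C
A8 | alternative 3 | (2R,3R,2''R,3''R)-5,7,5'',7''-tetrahydroxy-4',4'''-dimethoxy-3,3''-biflavanone (identical with 17) | COc1ccc([C@@H]2Oc3cc(O)cc(O)c3C(=O)[C@@H]2[C@H]2C(=O)c3c(O)cc(O)cc3O[C@H]2c2ccc(OC)cc2)cc1
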